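Freeze what stays the same from flask to flask, and start from the charges and readings.

| setting | Tuesday's | Saturday's | Sunday's |
|---|---|---|---|
| substrate | 1.00 M | 1.00 M | 1.00 M |
| coupling partner | 1.20 M | 1.20 M | 1.20 M |
| catalyst | 0.0500 M | 0.0750 M | 0.120 M |
| time |  |  | 11 h |

- Tuesday's run (time / h: [target] / M): 1.6: 0.271; 3.1: 0.416; 4.7: 0.497; 6.3: 0.543; 7.9: 0.573; 9.4: 0.583; 11: 0.603
- Saturday's run (time / h: [target] / M): 1.6: 0.364; 3.1: 0.528; 4.7: 0.609; 6.3: 0.652; 7.9: 0.668; 9.4: 0.680; 11: 0.696

(each reading ± 0.003 M)

- reaction order in [catalyst] at the outset, round the charge of the Tuesday's run, defined at two percent of the substrate turned into target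
- target in the Sunday's run at 11 h, as a share of the substrate charged

- Overall: substrate + coupling partner -> target, with catalyst as catalyst.
- Constant volume, constant temperature.
- A reading of a species includes what of it is bound.
- "The second partner" is coupling partner.
- An order is taken over about fifteen percent of the charge, up and down.

Let S and R be the charges of substrate and coupling partner and P the target made, and let D = ln[S(R−P)/(R(S−P))]. A rate proportional to catalyst, substrate and coupling partner makes D grow in proportion to catalyst and time.

Does catalyst act as a plain multiplier? At 1.6 h, Saturday's D is 1.52 times Tuesday's, against a catalyst ratio of 1.50. That is an order of 1.03 at equal time, but it is read far past the two-percent mark, so it is a provisional figure for the order asked.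

Does the multiplier last to the end? Tuesday's flask reads 4.51 M⁻¹ at 11 h, and this is φ, the progress per catalyst, D over the catalyst charge at a stated time. Saturday's flask reads 4.31 M⁻¹, which is lower, so φ is nearly constant but sags as catalyst rises.

Continuing that sag in step with catalyst gives Sunday's flask φ = 3.94 M⁻¹. My own reckoning for Sunday's flask is therefore 78.4% of the substrate.

The forecast expects 80%, within 76% to 83%, which is 1.6 percentage points above mine. For the order it gives 0.97, within 0.82 to 1.08. Its reading of the curves is “the catalyst is dying rather than the system reaching equilibrium”.

The simulation gives 79.2% for Sunday's flask and an order of 0.67 round Tuesday's charge, which is below the forecast's range.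

    active catalyst + substrate ⇌ catalyst-substrate complex, settled at all times (0.5050 M⁻¹)
    catalyst-substrate complex + coupling partner → target + active catalyst (14.36 M⁻¹ h⁻¹)
    coupling partner → lost reagent (0.1508 h⁻¹)
    catalyst → active catalyst (4.788 h⁻¹)

Sunday's 79.2% means φ = 4.09 M⁻¹, lower than Saturday's. The simulated Sunday run without the step from coupling partner to lost reagent reaches 96.1%, which means φ = 13.5 M⁻¹, or 3.30 times as much, so in Sunday's flask that step holds the target down by 17 points.

Readings and results were generated by integration with constants of no real substance; scatter was added.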